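## Retrosynthetic overview

1. Target 19 ⇐ one-pot Pd-deallylation and ketal hydrolysis of cis-epoxy alcohol ketal 17. The HMG ester, made from (R)-mevalonolactone by oxidising its C5 arm, is attached early and used as a control element, not added last.
2. Oxirane ⇐ hydroxyl-directed vanadium epoxidation of cyclohexa-2,5-dienol 16. This replaces the usual plan (nucleophilic epoxidation of a farnesyl quinone or monoketal, then regioselective C=O reduction) with reduce-first, electrophilic, OH-delivered epoxidation of the electron-rich farnesyl-bearing alkene.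
3. C4 carbinol ⇐ CBS reduction of quinone monoketal 15; this is the only reagent-controlled ring stereocentre, and C5/C6 are relayed from it.
4. Monoketal ⇐ PhI(OAc)2/MeOH dearomatisation of farnesyl salicyl alcohol 9 ⇐ arylcopper + farnesyl bromide ⇐ 4-bromo-2,5-dimethoxybenzaldehyde.
5. Ring order: the carbocycle is the benzene ring of 1 (never built); a temporary 1,3-dioxine is formed in step 3 and removed in step 5; the oxirane is the last ring formed (step 11).

Assumption: 1, 5 and 11 are taken as purchasable; species that exist only as metal alkoxides/borates before work-up, activated esters or catalyst-bound forms are not numbered.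

Abbreviation: farnesyl = (2E,6E)-3,7,11-trimethyldodeca-2,6,10-trien-1-yl.

## Route

Step 1
Reactants: 1 4-bromo-2,5-dimethoxybenzaldehyde
Product: 2 4-bromo-2-hydroxy-5-methoxybenzaldehyde
Conditions: BCl3 (1.5 equiv), CH2Cl2, −78 → 0 °C; aq. NaHCO3 work-up
Reagents that add atoms: none
Why: Chelation-controlled Lewis-acid O-demethylation, in which boron bridges the aldehyde oxygen and the ortho methoxy oxygen so that only the 2-OMe is cleaved and the 5-OMe survives.

Step 2
Reactants: 2 4-bromo-2-hydroxy-5-methoxybenzaldehyde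
Product: 3 5-bromo-2-(hydroxymethyl)-4-methoxyphenol
Conditions: NaBH4, MeOH/THF, 0 °C
Reagents that add atoms: none
Why: Borohydride reduction of the aldehyde to the salicyl alcohol, leaving aryl bromide and aryl ether untouched.

Step 3
Reactants: 3 5-bromo-2-(hydroxymethyl)-4-methoxyphenol
Product: 4 7-bromo-6-methoxy-2,2-dimethyl-4H-1,3-benzodioxine
Conditions: Me2C(OMe)2, PPTS (cat.), acetone, rt
Reagents that add atoms: 2,2-dimethoxypropane (COC(C)(C)OC)
Why: Acid-catalysed transacetalisation ties the phenol and benzylic OH into a six-membered acetonide, removing both acidic protons before the organolithium step.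

Step 4
Reactants: 4 7-bromo-6-methoxy-2,2-dimethyl-4H-1,3-benzodioxine; 5 (2E,6E)-farnesyl bromide
Product: 8 7-[(2E,6E)-farnesyl]-6-methoxy-2,2-dimethyl-4H-1,3-benzodioxine, via aryllithium 6 (not isolated), via arylcopper 7 (not isolated)
Conditions: t-BuLi (2.1 equiv), THF, −78 °C; CuBr·SMe2 (1.0 equiv), −78 → −40 °C; then 5, −78 → 0 °C
Reagents that add atoms: none
Why: Bromine–lithium exchange and transmetalation to the arylcopper, then copper-mediated SN2 (α-selective) allylic substitution of the primary bromide, which keeps the 2E,6E geometry because γ-attack would have to form a quaternary carbon.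

Step 5
Reactants: 8 7-[(2E,6E)-farnesyl]-6-methoxy-2,2-dimethyl-4H-1,3-benzodioxine
Product: 9 5-[(2E,6E)-farnesyl]-2-(hydroxymethyl)-4-methoxyphenol
Conditions: AcOH/THF/H2O (3:1:1), 40 °C
Reagents that add atoms: none
Why: Mild acetal hydrolysis frees the phenol and CH2OH; aqueous acetic acid does not protonate the trisubstituted alkenes, and the phenol is meta to the farnesyl group so no chroman can form.

Step 6
Reactants: 9 5-[(2E,6E)-farnesyl]-2-(hydroxymethyl)-4-methoxyphenol
Product: 10 5-[(2E,6E)-farnesyl]-2-(hydroxymethyl)-4,4-dimethoxycyclohexa-2,5-dien-1-one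
Conditions: PhI(OAc)2 (1.1 equiv), MeOH, 0 °C
Reagents that add atoms: methanol (CO)
Why: Hypervalent-iodine oxidative dearomatisation of a p-methoxyphenol, with methanol captured at the OMe-bearing para carbon, which places the ketone next to the CH2OH carbon and the ketal next to the farnesyl carbon without ambiguity.

Step 7
Reactants: 11 (R)-(−)-mevalonolactone
Product: 13 allyl (R)-mevalonate, via potassium (R)-mevalonate 12 (not isolated)
Conditions: KOH (1.0 equiv), H2O, rt; evaporate; allyl bromide, DMF, rt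
Reagents that add atoms: potassium hydroxide ([K+].[OH-]); allyl bromide (C=CCBr)
Why: Lactone saponification followed by SN2 O-alkylation of the carboxylate; the quaternary carbinol is not involved, so the (R) configuration is carried through unchanged.

Step 8
Reactants: 13 allyl (R)-mevalonate
Product: 14 (R)-HMG monoallyl ester [(3R)-3-hydroxy-3-methyl-5-oxo-5-(prop-2-enyloxy)pentanoic acid]
Conditions: TEMPO (0.2 equiv), PhI(OAc)2 (2.2 equiv), MeCN/H2O (1:1), rt
Reagents that add atoms: water (O)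
Why: TEMPO/PhI(OAc)2 oxoammonium oxidation takes the primary alcohol through the aldehyde hydrate to the acid while the tertiary OH and allyl alkene are inert, so the former C5 arm of mevalonate becomes the acylating carboxyl and the centre will read (S) once esterified.

Step 9
Reactants: 10 5-[(2E,6E)-farnesyl]-2-(hydroxymethyl)-4,4-dimethoxycyclohexa-2,5-dien-1-one; 14 (R)-HMG monoallyl ester
Product: 15 allyl {4-[(2E,6E)-farnesyl]-3,3-dimethoxy-6-oxocyclohexa-1,4-dien-1-yl}methyl (3S)-3-hydroxy-3-methylpentanedioate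
Conditions: EDC·HCl (1.3 equiv), DMAP (0.1 equiv), CH2Cl2, 0 °C
Reagents that add atoms: none
Why: Steglich esterification of the unhindered primary allylic alcohol, in which the tertiary hydroxyl of 14 cannot compete; the acyloxymethyl group then makes the C3 side larger for the reduction and its alkene electron-poorer for the epoxidation.

Step 10
Reactants: 15 allyl {4-[(2E,6E)-farnesyl]-3,3-dimethoxy-6-oxocyclohexa-1,4-dien-1-yl}methyl (3S)-3-hydroxy-3-methylpentanedioate
Product: 16 allyl {(6S)-4-[(2E,6E)-farnesyl]-6-hydroxy-3,3-dimethoxycyclohexa-1,4-dien-1-yl}methyl (3S)-3-hydroxy-3-methylpentanedioate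
Conditions: (R)-Me-CBS (0.3 equiv), catecholborane (2.5 equiv), PhMe, −78 °C; MeOH quench, pH 10 buffer wash; crude used at once
Reagents that add atoms: none
Why: Corey–Bakshi–Shibata reduction, in which the oxazaborolidine binds the carbonyl lone pair anti to the α-branched C(CH2O-acyl)= side (large) and syn to the unsubstituted CH= side (small), so the (R)-catalyst delivers hydride to the Re face and gives the (S)-carbinol (the spatial arrangement that reads R in the target), with exclusive 1,2-reduction and no reaction at esters or alkenes at −78 °C.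

Step 11
Reactants: 16 allyl {(6S)-4-[(2E,6E)-farnesyl]-6-hydroxy-3,3-dimethoxycyclohexa-1,4-dien-1-yl}methyl (3S)-3-hydroxy-3-methylpentanedioate
Product: 17 allyl {(1R,5R,6R)-1-[(2E,6E)-farnesyl]-5-hydroxy-2,2-dimethoxy-7-oxabicyclo[4.1.0]hept-3-en-4-yl}methyl (3S)-3-hydroxy-3-methylpentanedioate
Conditions: VO(acac)2 (5 mol%), t-BuOOH (decane, 1.5 equiv), 2,6-lutidine (0.2 equiv), 4 Å MS, CH2Cl2, 0 °C
Reagents that add atoms: tert-butyl hydroperoxide (CC(C)(C)OO)
Why: Vanadium-catalysed hydroxyl-directed epoxidation (Sharpless–Michaelson type), in which the V(V) alkoxide of the carbinol transfers oxygen to its own face and so sets both oxirane carbons cis to the OH; the alkyl-substituted farnesyl-bearing ring alkene is more nucleophilic than the one carrying the electron-withdrawing acyloxymethyl group, and the isolated farnesyl alkenes, having no directing OH, are not oxidised.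

Step 12
Reactants: 17 allyl {(1R,5R,6R)-1-[(2E,6E)-farnesyl]-5-hydroxy-2,2-dimethoxy-7-oxabicyclo[4.1.0]hept-3-en-4-yl}methyl (3S)-3-hydroxy-3-methylpentanedioate
Product: 19 (3S)-5-({(1R,5R,6R)-1-[(2E,6E)-farnesyl]-5-hydroxy-2-oxo-7-oxabicyclo[4.1.0]hept-3-en-4-yl}methoxy)-3-hydroxy-3-methyl-5-oxopentanoic acid, via ketal acid 18 (not isolated)
Conditions: Pd(PPh3)4 (5 mol%), morpholine (3 equiv), THF, 0 °C → rt; then 0.5 M aq. oxalic acid, rt
Reagents that add atoms: water (O)
Why: Tsuji–Trost deallylation (π-allyl palladium trapped by morpholine) frees the acid while the enone is still masked, so no aza-Michael addition is possible, and mild acid hydrolysis of the allylic dimethyl ketal then unveils the ketone without touching any stereocentre.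

## Compound list

1 | 4-bromo-2,5-dimethoxybenzaldehyde | COc1cc(C=O)c(OC)cc1Br | starting material
2 | 4-bromo-2-hydroxy-5-methoxybenzaldehyde | COc1cc(C=O)c(O)cc1Br | intermediate
3 | 5-bromo-2-(hydroxymethyl)-4-methoxyphenol | COc1cc(CO)c(O)cc1Br | intermediate
4 | 7-bromo-6-methoxy-2,2-dimethyl-4H-1,3-benzodioxine | COc1cc2COC(C)(C)Oc2cc1Br | intermediate
5 | (2E,6E)-farnesyl bromide [(2E,6E)-1-bromo-3,7,11-trimethyldodeca-2,6,10-triene] | CC(C)=CCC/C(C)=C/CC/C(C)=C/CBr | starting material
6 | (6-methoxy-2,2-dimethyl-4H-1,3-benzodioxin-7-yl)lithium | [Li]c1cc2OC(C)(C)OCc2cc1OC | intermediate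
7 | (6-methoxy-2,2-dimethyl-4H-1,3-benzodioxin-7-yl)copper(I) | [Cu]c1cc2OC(C)(C)OCc2cc1OC | intermediate
8 | 7-[(2E,6E)-farnesyl]-6-methoxy-2,2-dimethyl-4H-1,3-benzodioxine | CC(C)=CCC/C(C)=C/CC/C(C)=C/Cc1cc2OC(C)(C)OCc2cc1OC | intermediate
9 | 5-[(2E,6E)-farnesyl]-2-(hydroxymethyl)-4-methoxyphenol | CC(C)=CCC/C(C)=C/CC/C(C)=C/Cc1cc(O)c(CO)cc1OC | intermediate
10 | 5-[(2E,6E)-farnesyl]-2-(hydroxymethyl)-4,4-dimethoxycyclohexa-2,5-dien-1-one | CC(C)=CCC/C(C)=C/CC/C(C)=C/CC1=CC(=O)C(CO)=CC1(OC)OC | intermediate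
11 | (R)-(−)-mevalonolactone [(4R)-4-hydroxy-4-methyloxan-2-one] | C[C@@]1(O)CCOC(=O)C1 | starting material
12 | potassium (R)-mevalonate [potassium (3R)-3,5-dihydroxy-3-methylpentanoate] | [K+].OCC[C@@](C)(O)CC(=O)[O-] | intermediate
13 | allyl (R)-mevalonate [prop-2-enyl (3R)-3,5-dihydroxy-3-methylpentanoate] | OCC[C@@](C)(O)CC(=O)OCC=C | intermediate
14 | (R)-HMG monoallyl ester [(3R)-3-hydroxy-3-methyl-5-oxo-5-(prop-2-enyloxy)pentanoic acid] | OC(=O)C[C@@](C)(O)CC(=O)OCC=C | intermediate
15 | allyl {4-[(2E,6E)-farnesyl]-3,3-dimethoxy-6-oxocyclohexa-1,4-dien-1-yl}methyl (3S)-3-hydroxy-3-methylpentanedioate | CC(C)=CCC/C(C)=C/CC/C(C)=C/CC1=CC(=O)C(COC(=O)C[C@@](C)(O)CC(=O)OCC=C)=CC1(OC)OC | intermediate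
16 | allyl {(6S)-4-[(2E,6E)-farnesyl]-6-hydroxy-3,3-dimethoxycyclohexa-1,4-dien-1-yl}methyl (3S)-3-hydroxy-3-methylpentanedioate | CC(C)=CCC/C(C)=C/CC/C(C)=C/CC1=C[C@H](O)C(COC(=O)C[C@@](C)(O)CC(=O)OCC=C)=CC1(OC)OC | intermediate
17 | allyl {(1R,5R,6R)-1-[(2E,6E)-farnesyl]-5-hydroxy-2,2-dimethoxy-7-oxabicyclo[4.1.0]hept-3-en-4-yl}methyl (3S)-3-hydroxy-3-methylpentanedioate (OH cis to oxirane O) | CC(C)=CCC/C(C)=C/CC/C(C)=C/C[C@@]12O[C@@H]1[C@H](O)C(COC(=O)C[C@@](C)(O)CC(=O)OCC=C)=CC2(OC)OC | intermediate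
18 | (3S)-5-({(1R,5R,6R)-1-[(2E,6E)-farnesyl]-5-hydroxy-2,2-dimethoxy-7-oxabicyclo[4.1.0]hept-3-en-4-yl}methoxy)-3-hydroxy-3-methyl-5-oxopentanoic acid | CC(C)=CCC/C(C)=C/CC/C(C)=C/C[C@@]12O[C@@H]1[C@H](O)C(COC(=O)C[C@@](C)(O)CC(=O)O)=CC2(OC)OC | intermediate
19 | (3S)-5-({(1R,5R,6R)-1-[(2E,6E)-farnesyl]-5-hydroxy-2-oxo-7-oxabicyclo[4.1.0]hept-3-en-4-yl}methoxy)-3-hydroxy-3-methyl-5-oxopentanoic acid (CNP0134663.2) | CC(C)=CCC/C(C)=C/CC/C(C)=C/C[C@@]12O[C@@H]1[C@H](O)C(COC(=O)C[C@@](C)(O)CC(=O)O)=CC2=O | target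

## Step count and risk

Total step count: 12. Longest linear sequence: 10 (steps 1–6 and 9–12); steps 7–8 make the HMG fragment.

Three steps most likely to fail:

Step 11 (directed epoxidation). The bis-allylic dienol ketal 16 can ionise at the ketal and aromatise under V(V) Lewis acidity, and the second allylic alkene may compete. The fallback moves the whole end-game to a cyclic-ketal series that ionises far more slowly. It sets out from 15: transketalisation (ethylene glycol, PPTS, PhH, 4 Å MS) gives the spiro-dioxolane dienone ester F1. CBS reduction as in step 10 gives the (S)-dioxolane dienol F2. VO(acac)2/t-BuOOH gives the cis-epoxy alcohol dioxolane F3. Pd(PPh3)4/morpholine gives the dioxolane acid F4. Hydrolysis with 48% aq. HF/MeCN at 0 °C (harsher than for the dimethyl ketal, which is the price of this fallback) comes back to the route at 19.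

Step 10 (CBS reduction). The catalyst must tell an α-CH2O-acyl vinyl from an α-H vinyl on a cross-conjugated dienone, and the product is acid-labile. The fallback replaces asymmetric reduction by enzymatic kinetic resolution. It sets out from 15: Luche reduction (NaBH4, CeCl3·7H2O, MeOH, −78 °C) gives the C4-epimeric dienol mixture F5. Lipase PS (Burkholderia cepacia) with vinyl acetate in MTBE acylates, by Kazlauskas' rule, the (R)-carbinol epimer to the (4R)-dienyl acetate F6. The unreacted (S)-alcohol is 16, where the route is rejoined.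

Step 9 (Steglich acylation). The alcohol 10 is of Baylis–Hillman type, so DMAP may attack in SN2′ fashion, and the activated β-hydroxy acid 14 may lactonise or dehydrate. The fallback reverses the polarity of ester formation so that 14 is never activated. It sets out from 10: Appel reaction (CBr4, PPh3, CH2Cl2, −20 °C) gives the allylic bromide F7. The caesium carboxylate of 14 (Cs2CO3, DMF, 0 °C) displaces bromide at the primary carbon and comes back to the route at 15.

## Further compounds

F1 | step 11 | spiro-dioxolane dienone ester: allyl {4-[(2E,6E)-farnesyl]-3,3-(ethylenedioxy)-6-oxocyclohexa-1,4-dien-1-yl}methyl (3S)-3-hydroxy-3-methylpentanedioate | CC(C)=CCC/C(C)=C/CC/C(C)=C/CC1=CC(=O)C(COC(=O)C[C@@](C)(O)CC(=O)OCC=C)=CC12OCCO2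
F2 | step 11 | (S)-dioxolane dienol: allyl {(6S)-4-[(2E,6E)-farnesyl]-3,3-(ethylenedioxy)-6-hydroxycyclohexa-1,4-dien-1-yl}methyl (3S)-3-hydroxy-3-methylpentanedioate | CC(C)=CCC/C(C)=C/CC/C(C)=C/CC1=C[C@H](O)C(COC(=O)C[C@@](C)(O)CC(=O)OCC=C)=CC12OCCO2
F3 | step 11 | cis-epoxy alcohol dioxolane: allyl {(1R,5R,6R)-1-[(2E,6E)-farnesyl]-2,2-(ethylenedioxy)-5-hydroxy-7-oxabicyclo[4.1.0]hept-3-en-4-yl}methyl (3S)-3-hydroxy-3-methylpentanedioate | CC(C)=CCC/C(C)=C/CC/C(C)=C/C[C@@]12O[C@@H]1[C@H](O)C(COC(=O)C[C@@](C)(O)CC(=O)OCC=C)=CC23OCCO3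
F4 | step 11 | dioxolane acid: (3S)-5-({(1R,5R,6R)-1-[(2E,6E)-farnesyl]-2,2-(ethylenedioxy)-5-hydroxy-7-oxabicyclo[4.1.0]hept-3-en-4-yl}methoxy)-3-hydroxy-3-methyl-5-oxopentanoic acid | CC(C)=CCC/C(C)=C/CC/C(C)=C/C[C@@]12O[C@@H]1[C@H](O)C(COC(=O)C[C@@](C)(O)CC(=O)O)=CC23OCCO3
F5 | step 10 | C4-epimeric dienol mixture (16 and its carbinol epimer) | CC(C)=CCC/C(C)=C/CC/C(C)=C/CC1=CC(O)C(COC(=O)C[C@@](C)(O)CC(=O)OCC=C)=CC1(OC)OC
F6 | step 10 | (4R)-dienyl acetate: allyl {(6R)-6-acetoxy-4-[(2E,6E)-farnesyl]-3,3-dimethoxycyclohexa-1,4-dien-1-yl}methyl (3S)-3-hydroxy-3-methylpentanedioate | CC(C)=CCC/C(C)=C/CC/C(C)=C/CC1=C[C@@H](OC(C)=O)C(COC(=O)C[C@@](C)(O)CC(=O)OCC=C)=CC1(OC)OC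
F7 | step 9 | allylic bromide: 2-(bromomethyl)-5-[(2E,6E)-farnesyl]-4,4-dimethoxycyclohexa-2,5-dien-1-one | CC(C)=CCC/C(C)=C/CC/C(C)=C/CC1=CC(=O)C(CBr)=CC1(OC)OC
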